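# Proposed synthesis of (S)-(4-hydroxy-3,5-dimethoxyphenyl)[(3R,4R)-4-(4-hydroxy-3,5-dimethoxybenzyl)tetrahydrofuran-3-yl]methanol (20)

Compound numbers 1–20 are those fixed in the steps and the compound list below.

## Analysis of the target

Target 20 is a tetrahydrofuran lignan of the 9,9'-epoxylignan-7-ol type. Its only non-aromatic ring is an oxolane in which C2 and C5, on either side of O1, are unsubstituted methylene groups. C3 carries a secondary benzylic carbinol bearing a 4-hydroxy-3,5-dimethoxyphenyl group, and C4 carries a 4-hydroxy-3,5-dimethoxybenzyl group. There are three contiguous stereocentres: C3 (R) and C4 (R), whose substituents are trans on the ring, and the exocyclic carbinol carbon (S). The sensitive element is the para-hydroxybenzylic alcohol, which can ionise to a quinone methide under acid or base and whose benzylic C–O bond can be hydrogenolysed; the electron-rich phenols are also easily oxidised and are best carried as ethers. The synthesis is hard because the two aryl groups are identical while their linkers differ in oxidation level (CH2 against CHOH), so the skeleton must be built unsymmetrically, and because the ring has no functional handle at C2 or C5. The strategy rests on that last feature: O1 flanked by two CH2 groups with C3 and C4 trans is the pattern left when a CH2–O–CH2 unit adds across an E-alkene, so the C2–C3 and C4–C5 bonds can be made in one cycloaddition.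

## Retrosynthetic reasoning

**20 to 19.** The two phenolic O–benzyl bonds are cut last. Benzyl ethers survive the fluoride, peroxide, organolithium and hydride conditions used earlier. They are removed by neutral hydrogenolysis, which is the mildest option for the para-hydroxybenzylic alcohol of 20.

**19 to 18.** The carbinol C–H bond is cut, giving ketone 18. This takes the exocyclic stereocentre out of the ring-building problem. It is set at the end by hydride addition under control of the neighbouring ring stereocentre C3.

**18 to 13 and 16.** The bond between the carbonyl carbon and the aromatic ring is cut, giving N-methoxy-N-methylamide 13 and aryllithium 16. Aryllithium 16 comes from bromide 15, and 15 from the commercial bromophenol 14. Cutting here and not at the C3–carbonyl bond keeps the acyl carbon on C3, where the cycloaddition places it. The forward reaction must stop at single addition, which the chelated adduct 17 ensures.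

**13 to 11 to 9.** The amide C–N bond is traced through acid 11 to the imide C–N bond of cycloadduct 9. This exchange takes two routine operations and returns auxiliary 3.

**9 to 5 and 8.** This is the key disconnection. The C2–C3 and C4–C5 bonds are cut together, which removes the whole CH2–O–CH2 bridge as carbonyl ylide 8 and leaves E-enoyl imide 5. No other cut removes two ring bonds and both ring stereocentres at once while leaving the ring at its final oxidation level. The forward step must transfer the E geometry into the 3,4-trans relationship and choose one alkene face. Ylide 8 is released from silyl chloromethyl ether 7, which is made from alcohol 6.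

**5 to 2 and 4.** The C2=C3 double bond of the butenoyl chain is cut by cross-metathesis into allylarene 2 and acryloyl imide 4. A metathesis is chosen because it is neutral, so the acidic ArCH2 group between arene and alkene is never exposed to base. Allylarene 2 comes from the commercial allylphenol 1 by O-benzylation, and 4 from oxazolidinone 3 by N-acylation.

## Alternatives that were turned down

**Alternative 1:** The target is cut at the bond from the benzylic carbon to C4 and at the bond from C3 to the carbinol carbon, both traced to a butenolide core. In the forward step, lithiated dithiane A3 adds to the β-carbon of menthyloxybutenolide A2 anti to the acetal substituent, and the lactone enolate is trapped by aldehyde A4 to give lactone A1.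
- For: both aryl groups and all skeletal carbons are joined in one flask, and the two ring stereocentres come from a well-behaved acetal-directed conjugate addition and anti trapping. On reliability of ring stereocontrol this alternative is stronger than the chosen route, whose facial selectivity is untested.
- Against: no ring of the target is formed. A1 still needs desulfurisation with Raney Ni in the presence of benzyl ethers and a benzylic alcohol. Both the lactone carbonyl and the acetal carbon must be reduced to CH2OH. The resulting triol must then be cyclised through its two primary hydroxyls, while closure through the benzylic position is mechanistically easier. The aldol trapping is unlikely to control the carbinol centre.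
- Comparison: the chosen strategy delivers the ether ring at its final oxidation level, so no triol regiochemistry problem arises and fewer steps follow the key step.

**Alternative 2:** Only the bond from C2 to the ring carbon bearing the arylmethyl group is cut, leading to open-chain selenide A6, in which the other ring stereocentre and the carbinol are already present. In the forward step, Bu3SnH and AIBN generate an alkoxymethyl radical that closes 5-exo-trig onto the styrene, and the benzylic radical is reduced to give silyl ether A5.
- For: the carbinol and one ring stereocentre are set beforehand by acyclic chemistry. On the carbinol centre this alternative is stronger, because the chosen route leaves it to a late substrate-controlled reduction. The radical conditions are neutral.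
- Against: the step forms one bond and one stereocentre. The 3,4-trans relationship comes from a chair-like transition state with a pseudo-equatorial substituent, which is a preference and not a stereospecific outcome. A6 needs a long linear sequence, including a selenomethyl ether on a hindered primary alcohol, and stoichiometric tin and selenium.
- Comparison: the chosen strategy makes two ring bonds and the ring in one step, with trans fixed by the alkene geometry, from a precursor three steps from commercial material.

**Alternative 3:** The C2–O1 bond is cut after placing a carbonyl on C2, which leads to prochiral cyclobutanone A8, accessible from allylarene 2 by ketene [2+2] cycloaddition and dechlorination. In the forward step, H2O2 with a chiral phosphoric acid (or a Baeyer–Villiger monooxygenase) inserts oxygen into one of the two enantiotopic ring bonds to give lactone A7.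
- For: asymmetric catalysis replaces a stoichiometric auxiliary, and the precursor is short and symmetric. In atom and chirality economy this alternative is stronger.
- Against: only C4 is set, and the stereocentre lies one CH2 farther from the arene than in the 3-arylcyclobutanones best suited to acid-catalysed desymmetrisation. C3 and the carbinol must come from a lactone aldol with poor carbinol control. The lactone carbonyl is at the wrong oxidation level and must be reduced to a diol and re-closed, again with the benzylic hydroxyl competing. At least six steps follow the key step.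
- Comparison: the chosen strategy sets C3 and C4 together at the correct oxidation level and leaves the acyl carbon on C3 ready for the aryl nucleophile.

Key step: step 5

Assumption: with CsF in MeCN no chelating metal ion is present, so 5 is taken to react through its dipole-minimised anti-s-cis conformer, and the (R)-configured auxiliary is chosen on that basis.

## Route

Step 1
Reactants: 1 4-allyl-2,6-dimethoxyphenol
Product: 2 5-allyl-2-(benzyloxy)-1,3-dimethoxybenzene
Conditions: BnBr, K2CO3, DMF, rt
Reagents that add atoms: benzyl bromide, BrCc1ccccc1
Why: Williamson ether synthesis on the phenoxide; K2CO3 is too weak a base to move the allyl double bond into conjugation, so the terminal alkene needed for metathesis is kept.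

Step 2
Reactants: 3 (R)-4-benzyloxazolidin-2-one
Product: 4 (R)-3-acryloyl-4-benzyloxazolidin-2-one
Conditions: acryloyl chloride, Et3N, LiCl, THF, −20 °C to rt
Reagents that add atoms: acryloyl chloride, C=CC(Cl)=O
Why: N-acylation of the oxazolidinone; lithium coordination makes the carbamate N–H acidic enough for Et3N, so no strong base that would polymerise the acrylate is needed.

Step 3
Reactants: 2 5-allyl-2-(benzyloxy)-1,3-dimethoxybenzene; 4 (R)-3-acryloyl-4-benzyloxazolidin-2-one
Product: 5 (R)-4-benzyl-3-[(E)-4-(4-benzyloxy-3,5-dimethoxyphenyl)but-2-enoyl]oxazolidin-2-one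
Conditions: second-generation Grubbs catalyst RuCl2(=CHPh)(PCy3)(H2IMes) (5 mol %), 1,4-benzoquinone (10 mol %), CH2Cl2, 40 °C
Reagents that add atoms: none
Why: Olefin cross-metathesis between an electron-neutral terminal alkene and an electron-poor acryloyl partner, which favours the cross product and gives the E isomer under thermodynamic control. The neutral conditions leave the acidic ArCH2 group untouched, and benzoquinone suppresses migration of the allyl double bond by ruthenium hydrides.

Step 4
Reactants: 6 (trimethylsilyl)methanol
Product: 7 chloromethyl (trimethylsilyl)methyl ether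
Conditions: paraformaldehyde, HCl (g), neat, 0 °C; CaCl2; distillation
Reagents that add atoms: paraformaldehyde (formaldehyde unit), C=O; hydrogen chloride, Cl
Why: Chloromethylation of an alcohol through its hemiformal, giving the α-chloro ether; the C–Si bond is stable to anhydrous HCl at 0 °C.

Step 5
Reactants: 5 (R)-4-benzyl-3-[(E)-4-(4-benzyloxy-3,5-dimethoxyphenyl)but-2-enoyl]oxazolidin-2-one; 7 chloromethyl (trimethylsilyl)methyl ether
Product: 9 (R)-4-benzyl-3-{[(3R,4R)-4-(4-benzyloxy-3,5-dimethoxybenzyl)tetrahydrofuran-3-yl]carbonyl}oxazolidin-2-one, via carbonyl ylide 8 (not isolated)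
Conditions: CsF (anhydrous, 3 equiv), MeCN, rt, slow addition of 7 (2 equiv); separation of the two trans diastereomers on silica
Reagents that add atoms: none
Why: Proposed new method: fluoride attacks silicon of 7 and chloride leaves in a 1,3-elimination that releases ylide 8, a 4π-electron three-atom dipole, which adds to the electron-poor C=C of 5 in a concerted suprafacial [3+2] cycloaddition, so that C2–C3 and C4–C5 form together and the tetrahydrofuran is closed by intermolecular cycloaddition and not by a stepwise exo or endo closure. The closest known reaction type is the cycloaddition of this same non-stabilised ylide to achiral acrylates, fumarates and enones; the new element is the auxiliary-bearing enoyl imide. The E geometry of 5 is carried stereospecifically into the 3,4-trans relationship, so the relative configuration of C3 and C4 does not depend on the auxiliary. The absolute configuration is set by the alkene face attacked: without a chelating metal the imide should adopt the anti-s-cis conformation, in which the benzyl group of the (R)-auxiliary lies over the Re face of the α-carbon and the ylide adds to the Si face, which gives (3R,4R). Because the alkene is remote from the auxiliary stereocentre in that conformer, the bias is expected to be modest, and the step relies on the two trans adducts being diastereomers that can be separated on silica. The step needs cycloaddition to outrun deprotonation of the doubly activated ArCH2 group; sparingly soluble CsF in MeCN at room temperature and slow addition of 7 keep the medium only weakly basic. No regiochemical question arises because the dipole is symmetrical.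

Step 6
Reactants: 9 (R)-4-benzyl-3-{[(3R,4R)-4-(4-benzyloxy-3,5-dimethoxybenzyl)tetrahydrofuran-3-yl]carbonyl}oxazolidin-2-one
Product: 11 (3R,4R)-4-(4-benzyloxy-3,5-dimethoxybenzyl)tetrahydrofuran-3-carboxylic acid, via lithium peroxycarboxylate 10 (not isolated)
Conditions: LiOH, H2O2 (30 %), THF/H2O 3:1, 0 °C; Na2SO3 (aq); HCl (aq) to pH 2
Reagents that add atoms: hydrogen peroxide, OO (as LiOOH; one oxygen atom stays in 11); lithium hydroxide, [Li+].[OH-] (counter-ion of 10 only)
Why: Hydroperoxide cleavage of an N-acyloxazolidinone: the small α-effect nucleophile attacks the exocyclic carbonyl even of this α-branched imide, and sulfite reduces the peroxy acid salt to the carboxylate. Auxiliary 3 is recovered, and C3 is not at risk because the trans arrangement is the thermodynamically preferred one.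

Step 7
Reactants: 11 (3R,4R)-4-(4-benzyloxy-3,5-dimethoxybenzyl)tetrahydrofuran-3-carboxylic acid
Product: 13 (3R,4R)-4-(4-benzyloxy-3,5-dimethoxybenzyl)-N-methoxy-N-methyltetrahydrofuran-3-carboxamide, via acyl imidazole 12 (not isolated)
Conditions: 1,1'-carbonyldiimidazole, CH2Cl2, rt; then MeNH(OMe)·HCl, rt
Reagents that add atoms: N,O-dimethylhydroxylamine hydrochloride, CNOC.Cl; 1,1'-carbonyldiimidazole, O=C(n1ccnc1)n1ccnc1 (its imidazolyl group is carried only by 12)
Why: Amide formation through the acyl imidazole under essentially neutral conditions, so the α-stereocentre C3 is not epimerised.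

Step 8
Reactants: 14 4-bromo-2,6-dimethoxyphenol
Product: 15 2-(benzyloxy)-5-bromo-1,3-dimethoxybenzene
Conditions: BnBr, K2CO3, DMF, rt
Reagents that add atoms: benzyl bromide, BrCc1ccccc1
Why: Williamson ether synthesis; the aryl bromide is inert under these conditions.

Step 9
Reactants: 15 2-(benzyloxy)-5-bromo-1,3-dimethoxybenzene; 13 (3R,4R)-4-(4-benzyloxy-3,5-dimethoxybenzyl)-N-methoxy-N-methyltetrahydrofuran-3-carboxamide
Product: 18 (4-benzyloxy-3,5-dimethoxyphenyl)[(3R,4R)-4-(4-benzyloxy-3,5-dimethoxybenzyl)tetrahydrofuran-3-yl]methanone, via aryllithium 16 (not isolated), via tetrahedral lithium adduct 17 (not isolated)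
Conditions: 15, n-BuLi, THF, −78 °C; then 13, −78 °C; HCl (1 M aq) quench
Reagents that add atoms: none
Why: Weinreb ketone synthesis: bromine–lithium exchange gives 16, which adds only once because chelate 17 is stable at −78 °C and collapses to the ketone on acidic work-up. The benzyl ethers tolerate the aryllithium at this temperature, and the trans ring configuration is the stable one should any enolisation occur.

Step 10
Reactants: 18 (4-benzyloxy-3,5-dimethoxyphenyl)[(3R,4R)-4-(4-benzyloxy-3,5-dimethoxybenzyl)tetrahydrofuran-3-yl]methanone
Product: 19 (S)-(4-benzyloxy-3,5-dimethoxyphenyl)[(3R,4R)-4-(4-benzyloxy-3,5-dimethoxybenzyl)tetrahydrofuran-3-yl]methanol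
Conditions: LiBH(s-Bu)3, THF, −78 °C; H2O
Reagents that add atoms: none
Why: Felkin–Anh-controlled ketone reduction by a bulky hydride: with ring carbon C4 (bearing the arylmethyl group) as the large substituent anti to the incoming hydride and the OCH2 carbon C2 as the medium one, hydride adds to the face that gives the (S)-carbinol. A chelate between the carbonyl and O1 would direct attack to the same face, so both models agree.

Step 11
Reactants: 19 (S)-(4-benzyloxy-3,5-dimethoxyphenyl)[(3R,4R)-4-(4-benzyloxy-3,5-dimethoxybenzyl)tetrahydrofuran-3-yl]methanol
Product: 20 (S)-(4-hydroxy-3,5-dimethoxyphenyl)[(3R,4R)-4-(4-hydroxy-3,5-dimethoxybenzyl)tetrahydrofuran-3-yl]methanol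
Conditions: H2 (1 atm), Pd/C (10 wt %), EtOAc, rt, stopped at full conversion
Reagents that add atoms: none
Why: Hydrogenolysis of aryl benzyl ethers, which under neutral conditions in an aprotic solvent is much faster than cleavage of the secondary benzylic C–OH bond; no stereocentre is touched.

## Compound list

1 | 4-allyl-2,6-dimethoxyphenol | C=CCc1cc(OC)c(O)c(OC)c1 | starting material
2 | 5-allyl-2-(benzyloxy)-1,3-dimethoxybenzene | C=CCc1cc(OC)c(OCc2ccccc2)c(OC)c1 | intermediate
3 | (R)-4-benzyloxazolidin-2-one | O=C1N[C@H](Cc2ccccc2)CO1 | starting material
4 | (R)-3-acryloyl-4-benzyloxazolidin-2-one | C=CC(=O)N1[C@H](Cc2ccccc2)COC1=O | intermediate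
5 | (R)-4-benzyl-3-[(E)-4-(4-benzyloxy-3,5-dimethoxyphenyl)but-2-enoyl]oxazolidin-2-one | COc1cc(C/C=C/C(=O)N2[C@H](Cc3ccccc3)COC2=O)cc(OC)c1OCc1ccccc1 | intermediate
6 | (trimethylsilyl)methanol | OC[Si](C)(C)C | starting material
7 | chloromethyl (trimethylsilyl)methyl ether | ClCOC[Si](C)(C)C | intermediate
8 | carbonyl ylide (formaldehyde O-methylide) | C=[O+][CH2-] | intermediate (not isolated)
9 | (R)-4-benzyl-3-{[(3R,4R)-4-(4-benzyloxy-3,5-dimethoxybenzyl)tetrahydrofuran-3-yl]carbonyl}oxazolidin-2-one | COc1cc(C[C@H]2COC[C@@H]2C(=O)N2[C@H](Cc3ccccc3)COC2=O)cc(OC)c1OCc1ccccc1 | intermediate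
10 | lithium (3R,4R)-4-(4-benzyloxy-3,5-dimethoxybenzyl)tetrahydrofuran-3-carboperoxoate | [Li+].[O-]OC(=O)[C@H]1COC[C@@H]1Cc1cc(OC)c(OCc2ccccc2)c(OC)c1 | intermediate (not isolated)
11 | (3R,4R)-4-(4-benzyloxy-3,5-dimethoxybenzyl)tetrahydrofuran-3-carboxylic acid | OC(=O)[C@H]1COC[C@@H]1Cc1cc(OC)c(OCc2ccccc2)c(OC)c1 | intermediate
12 | 1-{[(3R,4R)-4-(4-benzyloxy-3,5-dimethoxybenzyl)tetrahydrofuran-3-yl]carbonyl}-1H-imidazole | O=C(n1ccnc1)[C@H]1COC[C@@H]1Cc1cc(OC)c(OCc2ccccc2)c(OC)c1 | intermediate (not isolated)
13 | (3R,4R)-4-(4-benzyloxy-3,5-dimethoxybenzyl)-N-methoxy-N-methyltetrahydrofuran-3-carboxamide | CON(C)C(=O)[C@H]1COC[C@@H]1Cc1cc(OC)c(OCc2ccccc2)c(OC)c1 | intermediate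
14 | 4-bromo-2,6-dimethoxyphenol | COc1cc(Br)cc(OC)c1O | starting material
15 | 2-(benzyloxy)-5-bromo-1,3-dimethoxybenzene | COc1cc(Br)cc(OC)c1OCc1ccccc1 | intermediate
16 | (4-benzyloxy-3,5-dimethoxyphenyl)lithium | [Li]c1cc(OC)c(OCc2ccccc2)c(OC)c1 | intermediate (not isolated)
17 | lithium (4-benzyloxy-3,5-dimethoxyphenyl)[(3R,4R)-4-(4-benzyloxy-3,5-dimethoxybenzyl)tetrahydrofuran-3-yl][methoxy(methyl)amino]methanolate | [Li+].[O-]C(N(C)OC)(c1cc(OC)c(OCc2ccccc2)c(OC)c1)[C@H]1COC[C@@H]1Cc1cc(OC)c(OCc2ccccc2)c(OC)c1 | intermediate (not isolated)
18 | (4-benzyloxy-3,5-dimethoxyphenyl)[(3R,4R)-4-(4-benzyloxy-3,5-dimethoxybenzyl)tetrahydrofuran-3-yl]methanone | COc1cc(C[C@H]2COC[C@@H]2C(=O)c2cc(OC)c(OCc3ccccc3)c(OC)c2)cc(OC)c1OCc1ccccc1 | intermediate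
19 | (S)-(4-benzyloxy-3,5-dimethoxyphenyl)[(3R,4R)-4-(4-benzyloxy-3,5-dimethoxybenzyl)tetrahydrofuran-3-yl]methanol | COc1cc(C[C@H]2COC[C@@H]2[C@H](O)c2cc(OC)c(OCc3ccccc3)c(OC)c2)cc(OC)c1OCc1ccccc1 | intermediate
20 | (S)-(4-hydroxy-3,5-dimethoxyphenyl)[(3R,4R)-4-(4-hydroxy-3,5-dimethoxybenzyl)tetrahydrofuran-3-yl]methanol | COc1cc(C[C@H]2COC[C@@H]2[C@H](O)c2cc(OC)c(O)c(OC)c2)cc(OC)c1O | target

## Step count and least certain steps

Total: 11 steps. Longest linear sequence: 8 steps (steps 1, 3, 5, 6, 7, 9, 10, 11, from 1).

**Step 5 (key step, proposed new method).** Three things may go wrong.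
- Facial discrimination may be poor, because the alkene is far from the auxiliary stereocentre in the non-chelated conformer; separation of the two trans adducts then costs material or fails.
- The sense of induction may be opposite to the model, in which case the enantiomeric auxiliary would serve.
- Fluoride may deprotonate the ArCH2 group faster than the ylide is trapped, moving the double bond into conjugation with the arene and destroying the dipolarophile.

Fallback (known chemistry; sets out from 2 and returns at 11): 2 is cross-metathesised with methyl acrylate, using the catalyst of step 3, to methyl (E)-4-(4-benzyloxy-3,5-dimethoxyphenyl)but-2-enoate F1. F1 is a less acidic, achiral enoate of the class for which the ylide cycloaddition is established. F1 is treated with 7 and CsF in MeCN to give racemic trans-methyl 4-(4-benzyloxy-3,5-dimethoxybenzyl)tetrahydrofuran-3-carboxylate F2. The enantiomers are separated by preparative chromatography on a chiral stationary phase to give methyl (3R,4R)-4-(4-benzyloxy-3,5-dimethoxybenzyl)tetrahydrofuran-3-carboxylate F3, with the configuration assigned by anomalous-dispersion crystallography of a crystalline derivative. Saponification with LiOH in THF/H2O gives 11.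

**Step 3.** Ruthenium hydrides may move the allyl double bond into conjugation before metathesis, giving a chain-shortened cinnamoyl product. The two imide carbonyls may also chelate and slow the catalyst, so that homodimerisation of 2 takes over.

Fallback (sets out from 2 and returns at 5): 2 is cross-metathesised with acrylic acid to (E)-4-(4-benzyloxy-3,5-dimethoxyphenyl)but-2-enoic acid F4. F4 is converted with pivaloyl chloride and Et3N in THF at −20 °C into (E)-4-(4-benzyloxy-3,5-dimethoxyphenyl)but-2-enoic pivalic anhydride F5. F5 acylates 3 in the presence of LiCl and Et3N to give 5.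

**Step 10.** Diastereofacial selectivity may be insufficient, because the two ring carbons flanking C3 differ only moderately in size, and the electron-rich ketone may react sluggishly at −78 °C.

Fallback (sets out from 18 and returns at 19; no new compound): substrate control is replaced by catalyst control in a Corey–Bakshi–Shibata reduction. The catalyst is (R)-1-methyl-3,3-diphenyltetrahydro-1H,3H-pyrrolo[1,2-c][1,3,2]oxazaborole with BH3·SMe2 in THF. With the aryl group as the large substituent it should deliver hydride to the face that gives the (S)-carbinol, which is the same sense as the substrate preference.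

**Step 11.** Hydrogenolysis may continue past the benzyl ethers and cleave the benzylic C–OH bond, which is activated by the para-oxygenated ring. Traces of acid on the catalyst may also ionise the carbinol and erode its configuration.

Fallback (sets out from 18 and returns at 20): the benzyl ethers are removed at the ketone stage, where no benzylic C–O bond is present (H2, Pd/C, EtOAc), giving (4-hydroxy-3,5-dimethoxyphenyl)[(3R,4R)-4-(4-hydroxy-3,5-dimethoxybenzyl)tetrahydrofuran-3-yl]methanone F6. Silylation with TBSCl and imidazole in DMF gives (4-tert-butyldimethylsilyloxy-3,5-dimethoxyphenyl)[(3R,4R)-4-(4-tert-butyldimethylsilyloxy-3,5-dimethoxybenzyl)tetrahydrofuran-3-yl]methanone F7. Reduction with LiBH(s-Bu)3 as in step 10 gives (S)-(4-tert-butyldimethylsilyloxy-3,5-dimethoxyphenyl)[(3R,4R)-4-(4-tert-butyldimethylsilyloxy-3,5-dimethoxybenzyl)tetrahydrofuran-3-yl]methanol F8. The aryl silyl ethers are cleaved with tetrabutylammonium fluoride buffered with acetic acid in THF at 0 °C to give 20.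

## Further compounds

F1 | step 5 | methyl (E)-4-(4-benzyloxy-3,5-dimethoxyphenyl)but-2-enoate | COC(=O)/C=C/Cc1cc(OC)c(OCc2ccccc2)c(OC)c1
F2 | step 5 | racemic trans-methyl 4-(4-benzyloxy-3,5-dimethoxybenzyl)tetrahydrofuran-3-carboxylate (both enantiomers) | COC(=O)[C@H]1COC[C@@H]1Cc1cc(OC)c(OCc2ccccc2)c(OC)c1.COC(=O)[C@@H]1COC[C@H]1Cc1cc(OC)c(OCc2ccccc2)c(OC)c1
F3 | step 5 | methyl (3R,4R)-4-(4-benzyloxy-3,5-dimethoxybenzyl)tetrahydrofuran-3-carboxylate | COC(=O)[C@H]1COC[C@@H]1Cc1cc(OC)c(OCc2ccccc2)c(OC)c1
F4 | step 3 | (E)-4-(4-benzyloxy-3,5-dimethoxyphenyl)but-2-enoic acid | OC(=O)/C=C/Cc1cc(OC)c(OCc2ccccc2)c(OC)c1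
F5 | step 3 | (E)-4-(4-benzyloxy-3,5-dimethoxyphenyl)but-2-enoic pivalic anhydride | CC(C)(C)C(=O)OC(=O)/C=C/Cc1cc(OC)c(OCc2ccccc2)c(OC)c1
F0 | step 10 | none | none
F6 | step 11 | (4-hydroxy-3,5-dimethoxyphenyl)[(3R,4R)-4-(4-hydroxy-3,5-dimethoxybenzyl)tetrahydrofuran-3-yl]methanone | COc1cc(C[C@H]2COC[C@@H]2C(=O)c2cc(OC)c(O)c(OC)c2)cc(OC)c1O
F7 | step 11 | (4-tert-butyldimethylsilyloxy-3,5-dimethoxyphenyl)[(3R,4R)-4-(4-tert-butyldimethylsilyloxy-3,5-dimethoxybenzyl)tetrahydrofuran-3-yl]methanone | COc1cc(C[C@H]2COC[C@@H]2C(=O)c2cc(OC)c(O[Si](C)(C)C(C)(C)C)c(OC)c2)cc(OC)c1O[Si](C)(C)C(C)(C)C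
F8 | step 11 | (S)-(4-tert-butyldimethylsilyloxy-3,5-dimethoxyphenyl)[(3R,4R)-4-(4-tert-butyldimethylsilyloxy-3,5-dimethoxybenzyl)tetrahydrofuran-3-yl]methanol | COc1cc(C[C@H]2COC[C@@H]2[C@H](O)c2cc(OC)c(O[Si](C)(C)C(C)(C)C)c(OC)c2)cc(OC)c1O[Si](C)(C)C(C)(C)C
A1 | alternative 1 | trans,trans-3-[(4-benzyloxy-3,5-dimethoxyphenyl)(hydroxy)methyl]-4-[2-(4-benzyloxy-3,5-dimethoxyphenyl)-1,3-dithian-2-yl]-5-(l-menthyloxy)dihydrofuran-2(3H)-one | COc1cc(C2(SCCCS2)[C@H]3[C@H](O[C@@H]4C[C@H](C)CC[C@H]4C(C)C)OC(=O)[C@@H]3[C@H](O)c3cc(OC)c(OCc4ccccc4)c(OC)c3)cc(OC)c1OCc1ccccc1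
A2 | alternative 1 | (5R)-5-[(1R,2S,5R)-menthyloxy]furan-2(5H)-one | O=C1C=C[C@H](O[C@@H]2C[C@H](C)CC[C@H]2C(C)C)O1
A3 | alternative 1 | 2-(4-benzyloxy-3,5-dimethoxyphenyl)-1,3-dithiane | COc1cc(C2SCCCS2)cc(OC)c1OCc1ccccc1
A4 | alternative 1 | 4-benzyloxy-3,5-dimethoxybenzaldehyde | COc1cc(C=O)cc(OC)c1OCc1ccccc1
A5 | alternative 2 | tert-butyl{(S)-(4-benzyloxy-3,5-dimethoxyphenyl)[(3R,4R)-4-(4-benzyloxy-3,5-dimethoxybenzyl)tetrahydrofuran-3-yl]methoxy}dimethylsilane | COc1cc(C[C@H]2COC[C@@H]2[C@H](O[Si](C)(C)C(C)(C)C)c2cc(OC)c(OCc3ccccc3)c(OC)c2)cc(OC)c1OCc1ccccc1
A6 | alternative 2 | tert-butyl{[(1S,2R,3E)-1,4-bis(4-benzyloxy-3,5-dimethoxyphenyl)-2-[(phenylselanylmethoxy)methyl]but-3-en-1-yl]oxy}dimethylsilane | COc1cc(/C=C/[C@H](COC[Se]c2ccccc2)[C@H](O[Si](C)(C)C(C)(C)C)c2cc(OC)c(OCc3ccccc3)c(OC)c2)cc(OC)c1OCc1ccccc1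
A7 | alternative 3 | (R)-4-(4-benzyloxy-3,5-dimethoxybenzyl)dihydrofuran-2(3H)-one | COc1cc(C[C@H]2COC(=O)C2)cc(OC)c1OCc1ccccc1
A8 | alternative 3 | 3-(4-benzyloxy-3,5-dimethoxybenzyl)cyclobutan-1-one | COc1cc(CC2CC(=O)C2)cc(OC)c1OCc1ccccc1
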